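The benzene ring (C3a, C4, C5, C6, C7, C7a) is cut at C4–C5 and C6–C7. What remains is the oxygen ring O1–C2–C3–C3a–C7a as an oxolane with exocyclic methylenes on C7a and C3a, whose trans C2/C3 stereocentres are C4 and C3 of D-galactono-1,4-lactone. One Diels–Alder reaction of this ring-locked 2-alkoxydiene with but-3-yn-2-one closes the carbocycle and, because O1 sits on C7a, delivers the acetyl group to C5, para to O1; dehydrogenation then gives the arene. The precursor is the bis-TBS ether of (4R,5S)-5-(3-hydroxyprop-1-en-2-yl)-2,3-dimethylideneoxolan-4-ol.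

Key step: step 9

Remark: atoms map as lactone C1 → C7a, C2 → C3a, C3 → C3, C4 → C2, C5 → the side-chain alkene carbon, C6 → the formyl carbon; the methylene carbons placed on C2, C1 and C5 become C4, C7 and the side-chain =CH2; TBS = tert-butyl(dimethyl)silyl, TBSO = its ether oxygen.

Step 1
Reactants: 1 D-galactono-1,4-lactone
Product: 2 5,6-O-isopropylidene-D-galactono-1,4-lactone
Conditions: Me2C(OMe)2, TsOH (cat.), acetone, rt
Reagents that add atoms: 2,2-dimethoxypropane, COC(C)(C)OC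
Why: Acid-catalysed transacetalisation caps the terminal 5,6-diol as a dioxolane, since the trans-2,3-diol on the five-membered lactone cannot be bridged.

Step 2
Reactants: 2 5,6-O-isopropylidene-D-galactono-1,4-lactone
Product: 3 2-deoxy-5,6-O-isopropylidene-D-lyxo-hexono-1,4-lactone
Conditions: SmI2 (3 equiv), HOCH2CH2OH, THF–HMPA, rt
Reagents that add atoms: none
Why: Samarium diiodide α-deoxygenation of an α-hydroxy lactone, in which two single-electron transfers expel O2 and the resulting samarium enolate is protonated at once by the diol, so the C3 hydroxyl and the centres C3, C4 and C5 should be kept.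

Step 3
Reactants: 3 2-deoxy-5,6-O-isopropylidene-D-lyxo-hexono-1,4-lactone
Product: 4 3-O-TBS-2-deoxy-5,6-O-isopropylidene-D-lyxo-hexono-1,4-lactone
Conditions: TBSCl, imidazole, DMF, rt
Reagents that add atoms: tert-butyl(chloro)dimethylsilane, CC(C)(C)[Si](C)(C)Cl
Why: Imidazole-promoted silylation of the only free hydroxyl, with a base too weak to cause β-elimination of the lactone.

Step 4
Reactants: 4 3-O-TBS-2-deoxy-5,6-O-isopropylidene-D-lyxo-hexono-1,4-lactone
Product: 7 (4R,5S)-4-(TBSO)-5-[(4R)-2,2-dimethyl-1,3-dioxolan-4-yl]-3-methylideneoxolan-2-one, via Mannich base 5 (not isolated), via trimethylammonium iodide 6 (not isolated)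
Conditions: LiN(SiMe3)2, THF, −78 °C; CH2=NMe2+ I−, −78 → −20 °C; MeI, rt; aq. NaHCO3, rt
Reagents that add atoms: N,N-dimethylmethyleneiminium iodide (Eschenmoser's salt), C=[N+](C)C.[I-]
Why: Eschenmoser methylenation, in which the cold lithium enolate undergoes a Mannich reaction, iodomethane quaternises the amine and bicarbonate induces β-elimination of trimethylamine, so the transient C2 stereocentre is erased.

Step 5
Reactants: 7 (4R,5S)-4-(TBSO)-5-[(4R)-2,2-dimethyl-1,3-dioxolan-4-yl]-3-methylideneoxolan-2-one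
Product: 8 (4R,5S)-4-(TBSO)-5-[(1R)-1,2-dihydroxyethyl]-3-methylideneoxolan-2-one
Conditions: AcOH–H2O (4:1), 40 °C
Reagents that add atoms: none
Why: Mild aqueous-acid hydrolysis of the terminal acetonide, which should cleave far faster than the hindered secondary silyl ether and leave the α-methylene lactone alone.

Step 6
Reactants: 8 (4R,5S)-4-(TBSO)-5-[(1R)-1,2-dihydroxyethyl]-3-methylideneoxolan-2-one
Product: 9 (4R,5S)-4-(TBSO)-5-[(1R)-2-(TBSO)-1-hydroxyethyl]-3-methylideneoxolan-2-one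
Conditions: TBSCl (1.05 equiv), Et3N, DMAP (cat.), CH2Cl2, 0 °C
Reagents that add atoms: tert-butyl(chloro)dimethylsilane, CC(C)(C)[Si](C)(C)Cl
Why: DMAP-catalysed silylation discriminates sterically in favour of the primary hydroxyl over the secondary carbinol.

Step 7
Reactants: 9 (4R,5S)-4-(TBSO)-5-[(1R)-2-(TBSO)-1-hydroxyethyl]-3-methylideneoxolan-2-one
Product: 10 (4R,5R)-4-(TBSO)-5-[(TBSO)acetyl]-3-methylideneoxolan-2-one
Conditions: Dess–Martin periodinane, NaHCO3, CH2Cl2, 0 °C → rt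
Reagents that add atoms: none
Why: Buffered Dess–Martin oxidation gives the ketone under non-basic conditions, so the adjacent ring carbon should not enolise and the β-silyloxy group should not eliminate (the descriptor at C5 changes by priority only).

Step 8
Reactants: 10 (4R,5R)-4-(TBSO)-5-[(TBSO)acetyl]-3-methylideneoxolan-2-one
Product: 12 (4R,5S)-4-(TBSO)-5-[3-(TBSO)prop-1-en-2-yl]-2,3-dimethylideneoxolane, via mono-olefin lactone 11 (not isolated)
Conditions: Cp2TiMe2 (5 equiv), toluene–THF, 65 °C, dark; filtration through basic alumina (hexane, 1% Et3N)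
Reagents that add atoms: dimethyltitanocene Cp2TiMe2, C[Ti](C)(C1C=CC=C1)C1C=CC=C1
Why: Petasis methylenation, in which thermally generated Cp2Ti=CH2 olefinates first the ketone and then the lactone carbonyl through oxatitanacyclobutanes; the carbene is non-basic, so the centre next to the ketone is kept, and enoates and lactones are known to give 2-alkoxy-1,3-dienes this way.

Step 9
Reactants: 12 (4R,5S)-4-(TBSO)-5-[3-(TBSO)prop-1-en-2-yl]-2,3-dimethylideneoxolane; 13 but-3-yn-2-one
Product: 14 1-{(2S,3R)-3-(TBSO)-2-[3-(TBSO)prop-1-en-2-yl]-2,3,4,7-tetrahydro-1-benzofuran-5-yl}ethan-1-one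
Conditions: but-3-yn-2-one (3 equiv), K2CO3 (powder), BHT (cat.), toluene, 50 °C, sealed tube; filtration, evaporation
Reagents that add atoms: none
Why: The ring-locked s-cis diene C7=C7a–C3a=C4 and the ynone should combine in a concerted thermal [4+2] cycloaddition of normal electron demand, suprafacial on both partners; the closest known reaction type is the Diels–Alder addition of 2-alkoxy- and 2-silyloxy-1,3-dienes to alkynyl ketones. The six-membered carbocycle C3a–C4–C5–C6–C7–C7a is closed intermolecularly by forming C4–C5 and C6–C7 in one event, which leaves a 1,4-cyclohexadiene one oxidation level below the arene. No stereocentre is created, and C2 and C3 lie outside the reacting π-system and are not touched. The step needs regioselectivity: the lone pair of O1 on C7a raises the HOMO coefficient at C7, which bonds to the electron-poor β-carbon of the ynone, so the acyl-bearing carbon becomes C5, para to O1, while the alkyl branch on C3a opposes this only weakly. Powdered K2CO3 keeps the medium free of acid, so that neither the exocyclic enol ether nor the allylic C3 silyl ether ionises, and BHT suppresses radical oligomerisation of the ynone.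

Step 10
Reactants: 14 1-{(2S,3R)-3-(TBSO)-2-[3-(TBSO)prop-1-en-2-yl]-2,3,4,7-tetrahydro-1-benzofuran-5-yl}ethan-1-one
Product: 15 1-{(2S,3R)-3-(TBSO)-2-[3-(TBSO)prop-1-en-2-yl]-2,3-dihydro-1-benzofuran-5-yl}ethan-1-one
Conditions: DDQ (1.05 equiv), NaHCO3 (solid), CH2Cl2, 0 °C
Reagents that add atoms: none
Why: Dehydrogenative aromatisation of a 1,4-cyclohexadiene, in which DDQ abstracts hydride from a doubly allylic CH2 (C4 or C7) and the arenium ion loses a proton, which should be much faster than any ionisation at C3 in the buffered medium.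

Step 11
Reactants: 15 1-{(2S,3R)-3-(TBSO)-2-[3-(TBSO)prop-1-en-2-yl]-2,3-dihydro-1-benzofuran-5-yl}ethan-1-one
Product: 16 (1R)-1-{(2S,3R)-3-(TBSO)-2-[3-(TBSO)prop-1-en-2-yl]-2,3-dihydro-1-benzofuran-5-yl}ethan-1-ol
Conditions: RuCl[(R,R)-TsDPEN](p-cymene) (2 mol%), HCO2H–Et3N (5:2), CH2Cl2, rt
Reagents that add atoms: none
Why: Noyori asymmetric transfer hydrogenation, in which the (R,R)-catalyst should set the (R)-carbinol of the aryl methyl ketone under catalyst control (the ring stereocentres are remote) without reducing the isolated 1,1-disubstituted alkene.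

Step 12
Reactants: 16 (1R)-1-{(2S,3R)-3-(TBSO)-2-[3-(TBSO)prop-1-en-2-yl]-2,3-dihydro-1-benzofuran-5-yl}ethan-1-ol; 17 tiglic acid [(2E)-2-methylbut-2-enoic acid]
Product: 18 (1R)-1-{(2S,3R)-3-(TBSO)-2-[3-(TBSO)prop-1-en-2-yl]-2,3-dihydro-1-benzofuran-5-yl}ethyl (2E)-2-methylbut-2-enoate
Conditions: tiglic acid (1.5 equiv), DCC, DMAP, CH2Cl2, 0 °C → rt
Reagents that add atoms: none
Why: Steglich esterification acylates the unhindered benzylic hydroxyl at oxygen under neutral conditions, so the carbinol configuration and the E geometry of the acid should be retained.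

Step 13
Reactants: 18 (1R)-1-{(2S,3R)-3-(TBSO)-2-[3-(TBSO)prop-1-en-2-yl]-2,3-dihydro-1-benzofuran-5-yl}ethyl (2E)-2-methylbut-2-enoate
Product: 20 (1R)-1-[(2S,3R)-3-hydroxy-2-(3-hydroxyprop-1-en-2-yl)-2,3-dihydro-1-benzofuran-5-yl]ethyl (2E)-2-methylbut-2-enoate, via C3 mono-silyl ether 19 (not isolated)
Conditions: Bu4NF, AcOH (1:1), THF, 0 °C → rt
Reagents that add atoms: none
Why: Fluoride-induced desilylation buffered with acetic acid, so that the ester is not cleaved and the benzylic positions do not ionise; the primary allylic ether should fall first and the hindered C3 ether after it.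

Step 14
Reactants: 20 (1R)-1-[(2S,3R)-3-hydroxy-2-(3-hydroxyprop-1-en-2-yl)-2,3-dihydro-1-benzofuran-5-yl]ethyl (2E)-2-methylbut-2-enoate
Product: 21 (1R)-1-[(2S,3R)-3-hydroxy-2-(3-oxoprop-1-en-2-yl)-2,3-dihydro-1-benzofuran-5-yl]ethyl (2E)-2-methylbut-2-enoate
Conditions: [Cu(MeCN)4]OTf (5 mol%), 2,2'-bipyridine (5 mol%), TEMPO (5 mol%), N-methylimidazole (10 mol%), MeCN, air, rt
Reagents that add atoms: none
Why: Copper/nitroxyl aerobic alcohol oxidation, which is sterically selective for the primary allylic alcohol over the secondary C3 carbinol; the trans C2/C3 arrangement also prevents lactol formation and over-oxidation.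

Step 15
Reactants: 21 (1R)-1-[(2S,3R)-3-hydroxy-2-(3-oxoprop-1-en-2-yl)-2,3-dihydro-1-benzofuran-5-yl]ethyl (2E)-2-methylbut-2-enoate
Product: 22 (1R)-1-[(2S,3R)-3-(acetyloxy)-2-(3-oxoprop-1-en-2-yl)-2,3-dihydro-1-benzofuran-5-yl]ethyl (2E)-2-methylbut-2-enoate
Conditions: Ac2O, pyridine, DMAP (cat.), CH2Cl2, 0 °C
Reagents that add atoms: acetic anhydride, CC(=O)OC(C)=O
Why: DMAP-catalysed O-acetylation of the remaining secondary hydroxyl at 0 °C, mild enough that acetic acid should not be eliminated across C2–C3 and the enal should stay intact.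

Compound list
1 | D-galactono-1,4-lactone | O=C1[C@H](O)[C@@H](O)[C@@H](O1)[C@H](O)CO | starting material
2 | 5,6-O-isopropylidene-D-galactono-1,4-lactone | O=C1[C@H](O)[C@@H](O)[C@@H](O1)[C@H]2COC(C)(C)O2 | intermediate
3 | 2-deoxy-5,6-O-isopropylidene-D-lyxo-hexono-1,4-lactone | O=C1C[C@@H](O)[C@@H](O1)[C@H]2COC(C)(C)O2 | intermediate
4 | 3-O-TBS-2-deoxy-5,6-O-isopropylidene-D-lyxo-hexono-1,4-lactone | O=C1C[C@@H](O[Si](C)(C)C(C)(C)C)[C@@H](O1)[C@H]2COC(C)(C)O2 | intermediate
5 | 3-O-TBS-2-deoxy-2-C-[(dimethylamino)methyl]-5,6-O-isopropylidene-D-galactono-1,4-lactone (2,3-trans Mannich base, not isolated) | O=C1[C@H](CN(C)C)[C@@H](O[Si](C)(C)C(C)(C)C)[C@@H](O1)[C@H]2COC(C)(C)O2 | intermediate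
6 | 3-O-TBS-2-deoxy-5,6-O-isopropylidene-2-C-[(trimethylammonio)methyl]-D-galactono-1,4-lactone iodide (not isolated) | O=C1[C@H](C[N+](C)(C)C)[C@@H](O[Si](C)(C)C(C)(C)C)[C@@H](O1)[C@H]2COC(C)(C)O2.[I-] | intermediate
7 | (4R,5S)-4-(TBSO)-5-[(4R)-2,2-dimethyl-1,3-dioxolan-4-yl]-3-methylideneoxolan-2-one | O=C1C(=C)[C@@H](O[Si](C)(C)C(C)(C)C)[C@@H](O1)[C@H]2COC(C)(C)O2 | intermediate
8 | (4R,5S)-4-(TBSO)-5-[(1R)-1,2-dihydroxyethyl]-3-methylideneoxolan-2-one | O=C1C(=C)[C@@H](O[Si](C)(C)C(C)(C)C)[C@@H](O1)[C@H](O)CO | intermediate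
9 | (4R,5S)-4-(TBSO)-5-[(1R)-2-(TBSO)-1-hydroxyethyl]-3-methylideneoxolan-2-one | O=C1C(=C)[C@@H](O[Si](C)(C)C(C)(C)C)[C@@H](O1)[C@H](O)CO[Si](C)(C)C(C)(C)C | intermediate
10 | (4R,5R)-4-(TBSO)-5-[(TBSO)acetyl]-3-methylideneoxolan-2-one | O=C1C(=C)[C@@H](O[Si](C)(C)C(C)(C)C)[C@@H](O1)C(=O)CO[Si](C)(C)C(C)(C)C | intermediate
11 | (4R,5S)-4-(TBSO)-5-[3-(TBSO)prop-1-en-2-yl]-3-methylideneoxolan-2-one (not isolated) | O=C1C(=C)[C@@H](O[Si](C)(C)C(C)(C)C)[C@@H](O1)C(=C)CO[Si](C)(C)C(C)(C)C | intermediate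
12 | (4R,5S)-4-(TBSO)-5-[3-(TBSO)prop-1-en-2-yl]-2,3-dimethylideneoxolane | C=C(CO[Si](C)(C)C(C)(C)C)[C@@H]1OC(=C)C(=C)[C@H]1O[Si](C)(C)C(C)(C)C | intermediate
13 | but-3-yn-2-one | CC(=O)C#C | starting material
14 | 1-{(2S,3R)-3-(TBSO)-2-[3-(TBSO)prop-1-en-2-yl]-2,3,4,7-tetrahydro-1-benzofuran-5-yl}ethan-1-one | C=C(CO[Si](C)(C)C(C)(C)C)[C@@H]1OC2=C(CC(C(C)=O)=CC2)[C@H]1O[Si](C)(C)C(C)(C)C | intermediate
15 | 1-{(2S,3R)-3-(TBSO)-2-[3-(TBSO)prop-1-en-2-yl]-2,3-dihydro-1-benzofuran-5-yl}ethan-1-one | C=C(CO[Si](C)(C)C(C)(C)C)[C@@H]1Oc2ccc(C(C)=O)cc2[C@H]1O[Si](C)(C)C(C)(C)C | intermediate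
16 | (1R)-1-{(2S,3R)-3-(TBSO)-2-[3-(TBSO)prop-1-en-2-yl]-2,3-dihydro-1-benzofuran-5-yl}ethan-1-ol | C=C(CO[Si](C)(C)C(C)(C)C)[C@@H]1Oc2ccc([C@@H](C)O)cc2[C@H]1O[Si](C)(C)C(C)(C)C | intermediate
17 | tiglic acid, (2E)-2-methylbut-2-enoic acid | C/C=C(\C)C(=O)O | starting material
18 | (1R)-1-{(2S,3R)-3-(TBSO)-2-[3-(TBSO)prop-1-en-2-yl]-2,3-dihydro-1-benzofuran-5-yl}ethyl (2E)-2-methylbut-2-enoate | C=C(CO[Si](C)(C)C(C)(C)C)[C@@H]1Oc2ccc([C@@H](C)OC(=O)/C(C)=C/C)cc2[C@H]1O[Si](C)(C)C(C)(C)C | intermediate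
19 | (1R)-1-[(2S,3R)-3-(TBSO)-2-(3-hydroxyprop-1-en-2-yl)-2,3-dihydro-1-benzofuran-5-yl]ethyl (2E)-2-methylbut-2-enoate (not isolated) | C=C(CO)[C@@H]1Oc2ccc([C@@H](C)OC(=O)/C(C)=C/C)cc2[C@H]1O[Si](C)(C)C(C)(C)C | intermediate
20 | (1R)-1-[(2S,3R)-3-hydroxy-2-(3-hydroxyprop-1-en-2-yl)-2,3-dihydro-1-benzofuran-5-yl]ethyl (2E)-2-methylbut-2-enoate | C=C(CO)[C@@H]1Oc2ccc([C@@H](C)OC(=O)/C(C)=C/C)cc2[C@H]1O | intermediate
21 | (1R)-1-[(2S,3R)-3-hydroxy-2-(3-oxoprop-1-en-2-yl)-2,3-dihydro-1-benzofuran-5-yl]ethyl (2E)-2-methylbut-2-enoate | C=C(C=O)[C@@H]1Oc2ccc([C@@H](C)OC(=O)/C(C)=C/C)cc2[C@H]1O | intermediate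
22 | (1R)-1-[(2S,3R)-3-(acetyloxy)-2-(3-oxoprop-1-en-2-yl)-2,3-dihydro-1-benzofuran-5-yl]ethyl (2E)-2-methylbut-2-enoate | C=C(C=O)[C@@H]1Oc2ccc([C@@H](C)OC(=O)/C(C)=C/C)cc2[C@H]1OC(C)=O | target

Total step count: 15. Longest linear sequence: 15 steps (1 → 22).

Steps most likely to fail

Step 9. Oligomerisation of the diene or of the ynone may outrun the cycloaddition, the para orientation may erode, or silanol may be lost from the adduct under traces of acid. Fallback: the ynone is replaced by an ester dienophile that cannot enolise and tolerates more heat, and the methyl ketone is built afterwards. Diene 12 would be heated with methyl propiolate (K2CO3, toluene, 80 °C) to give methyl (2S,3R)-3-(TBSO)-2-[3-(TBSO)prop-1-en-2-yl]-2,3,4,7-tetrahydro-1-benzofuran-5-carboxylate F1. DDQ would dehydrogenate it to methyl (2S,3R)-3-(TBSO)-2-[3-(TBSO)prop-1-en-2-yl]-2,3-dihydro-1-benzofuran-5-carboxylate F2, at which stage a regioisomeric ester could be removed. MeNH(OMe)·HCl with i-PrMgCl (THF, −20 °C) would give (2S,3R)-3-(TBSO)-2-[3-(TBSO)prop-1-en-2-yl]-N-methoxy-N-methyl-2,3-dihydro-1-benzofuran-5-carboxamide F3, and MeMgBr would convert this amide into ketone 15, where the route is rejoined.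

Step 8. The diene may degrade or dimerise during the prolonged heating that the lactone carbonyl needs, or the second olefination may stall. Fallback: the two olefinations are separated, so that only the lactone needs a titanium carbene and this one is used cold. Ketone 10 would be methylenated chemoselectively with Zn, CH2Br2 and TiCl4 (THF–CH2Cl2, 0 °C; Lombardo–Takai conditions, to which lactones are inert) to give 11, now isolated. Compound 11 would then be converted into 12 with Cp2Ti(μ-Cl)(μ-CH2)AlMe2 (pyridine, THF–toluene, −40 → 0 °C). The route is rejoined at 12 and no compound outside the list arises (F0).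

Step 4. The β-silyloxy group may be eliminated from the lithium enolate before the sparingly soluble iminium salt has reacted. Fallback: the methylene is introduced before silylation through the alkoxide–enolate dianion, which cannot expel oxide. Hydroxy lactone 3 would be treated with LiN(i-Pr)2 (2.2 equiv, THF, −78 → −40 °C) and Eschenmoser's salt to give the 2,3-trans Mannich base 2-deoxy-2-C-[(dimethylamino)methyl]-5,6-O-isopropylidene-D-galactono-1,4-lactone F4. MeI would convert it into 2-deoxy-5,6-O-isopropylidene-2-C-[(trimethylammonio)methyl]-D-galactono-1,4-lactone iodide F5, and aqueous NaHCO3 would eliminate trimethylamine to give 2-deoxy-5,6-O-isopropylidene-2-methylidene-D-lyxo-hexono-1,4-lactone F6. TBSOTf with 2,6-lutidine (CH2Cl2, −78 °C) would silylate this alcohol to 7, where the route is rejoined.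

Further compounds
F1 | step 9 | methyl (2S,3R)-3-(TBSO)-2-[3-(TBSO)prop-1-en-2-yl]-2,3,4,7-tetrahydro-1-benzofuran-5-carboxylate | C=C(CO[Si](C)(C)C(C)(C)C)[C@@H]1OC2=C(CC(C(=O)OC)=CC2)[C@H]1O[Si](C)(C)C(C)(C)C
F2 | step 9 | methyl (2S,3R)-3-(TBSO)-2-[3-(TBSO)prop-1-en-2-yl]-2,3-dihydro-1-benzofuran-5-carboxylate | C=C(CO[Si](C)(C)C(C)(C)C)[C@@H]1Oc2ccc(C(=O)OC)cc2[C@H]1O[Si](C)(C)C(C)(C)C
F3 | step 9 | (2S,3R)-3-(TBSO)-2-[3-(TBSO)prop-1-en-2-yl]-N-methoxy-N-methyl-2,3-dihydro-1-benzofuran-5-carboxamide | C=C(CO[Si](C)(C)C(C)(C)C)[C@@H]1Oc2ccc(C(=O)N(C)OC)cc2[C@H]1O[Si](C)(C)C(C)(C)C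
F0 | step 8 | none | none
F4 | step 4 | 2-deoxy-2-C-[(dimethylamino)methyl]-5,6-O-isopropylidene-D-galactono-1,4-lactone | O=C1[C@H](CN(C)C)[C@@H](O)[C@@H](O1)[C@H]2COC(C)(C)O2
F5 | step 4 | 2-deoxy-5,6-O-isopropylidene-2-C-[(trimethylammonio)methyl]-D-galactono-1,4-lactone iodide | O=C1[C@H](C[N+](C)(C)C)[C@@H](O)[C@@H](O1)[C@H]2COC(C)(C)O2.[I-]
F6 | step 4 | 2-deoxy-5,6-O-isopropylidene-2-methylidene-D-lyxo-hexono-1,4-lactone | O=C1C(=C)[C@@H](O)[C@@H](O1)[C@H]2COC(C)(C)O2
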